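**Retrosynthetic overview**

1. Endgame: removal of two N-Boc groups; before that, both aryl–indolyl bonds (C5–C3' and C8–C3') are made by a double Suzuki coupling on 5,8-dibromo-7-methoxy-2,2-dimethyl-2H-chromen-6-ol.
2. Key disconnection: the pyran ring is opened at O1–C2 and at C3–C4, giving 3,6-dibromo-2,5-dihydroxy-4-methoxybenzaldehyde and (2-methylprop-1-enyl)boronic acid. Forward, one amine-catalysed cascade makes both bonds: boronate-tethered alkenyl transfer to an iminium, amine loss to a vinyl ortho-quinone methide, oxa-6π closure. The B–O tether and the C4–N bond are temporary.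
3. Enabling feature: O1 sits on C8a, ortho to C4a, which carries C4, so O1–C8a–C4a–C4 is a masked salicylaldehyde. The pyran ring O1–C2(Me)2–C3=C4–C4a=C8a is the ring-closed valence isomer of a 1-oxatriene. The second oxygen (C6–OH) is meta to C4a and cannot compete.
4. The aldehyde comes from 2-hydroxy-4-methoxybenzaldehyde by Elbs para-hydroxylation (the C6 oxygen of the target) and bromination of the two remaining ring positions (future C5 and C8).
5. Ring order: benzene ring bought; pyran ring closed in step 3; the two bought indole rings attached in step 4.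

Key step: step 3

Remark: the target has no stereocentre, and the two aryl–indolyl axes are treated as freely rotating because the SMILES defines no axial configuration. Compounds 1, 5 and 9 are taken as commercially available.

**Route**

Step 1
Reactants: 1 2-hydroxy-4-methoxybenzaldehyde
Product: 3 2,5-dihydroxy-4-methoxybenzaldehyde, via aryl sulfate 2 (not isolated)
Conditions: K2S2O8, aq KOH, 10 °C to rt; then aq HCl, 90 °C
Reagents that add atoms: potassium peroxodisulfate, [K+].[K+].[O-]S(=O)(=O)OOS(=O)(=O)[O-]
Why: Elbs persulfate oxidation, in which the phenoxide of 1 attacks a peroxide oxygen through its para carbon (C5, the only free position para to the hydroxyl) and acid hydrolysis of aryl sulfate 2 should release the hydroquinone.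

Step 2
Reactants: 3 2,5-dihydroxy-4-methoxybenzaldehyde
Product: 4 3,6-dibromo-2,5-dihydroxy-4-methoxybenzaldehyde
Conditions: Br2 (2.1 equiv), AcOH, 15 °C to rt, dark
Reagents that add atoms: bromine, BrBr
Why: Electrophilic aromatic bromination at the only two free ring positions, C3 (ortho to the 2-hydroxyl and the 4-methoxy group) and C6 (ortho to the 5-hydroxyl); any quinone formed by oxidation should take up HBr by conjugate addition and return to a ring-brominated hydroquinone.

Step 3
Reactants: 4 3,6-dibromo-2,5-dihydroxy-4-methoxybenzaldehyde; 5 (2-methylprop-1-en-1-yl)boronic acid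
Product: 8 5,8-dibromo-7-methoxy-2,2-dimethyl-2H-chromen-6-ol, via Petasis amine adduct 6 (not isolated), via vinyl ortho-quinone methide 7 (not isolated)
Conditions: Bn2NH (0.4 equiv), 1,4-dioxane, 90 °C, Ar
Reagents that add atoms: none
Why: This is the catalytic Petasis (borono-Mannich) condensation/cyclisation known for salicylaldehydes and alkenylboronic acids: Bn2NH and the aldehyde of 4 form an ortho-phenoxide iminium, boronic acid 5 binds the ortho oxygen (future O1) as a tetracoordinate boronate and passes its alkenyl carbon (future C3) to the iminium carbon (future C4) within this temporary B–O tether, giving amine 6. At 90 °C the ortho-hydroxybenzylic amine 6 should expel Bn2NH, which re-enters the cycle, to give vinyl ortho-quinone methide 7, and thermal oxa-6π electrocyclisation of the 1-oxatriene O=C8a–C4a=C4–C3=C2 then forms O1–C2. The pyran ring is the only ring closed, by a disrotatory six-electron electrocyclic closure that is driven by the return of aromaticity to the carbocycle. No stereocentre results, since the carbon stereocentre of 6 forms racemic and is erased on amine loss and C2 carries two identical methyl groups. The step needs regioselectivity between the two phenols and chemoselectivity against the aryl bromides: only the 2-hydroxyl is ortho to the formyl group (the 5-hydroxyl is meta and binds boron only reversibly), and the C–Br bonds are inert without a transition metal.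

Step 4
Reactants: 8 5,8-dibromo-7-methoxy-2,2-dimethyl-2H-chromen-6-ol; 9 tert-butyl 3-(4,4,5,5-tetramethyl-1,3,2-dioxaborolan-2-yl)-1H-indole-1-carboxylate (3 equiv)
Product: 10 di-tert-butyl 3,3'-(6-hydroxy-7-methoxy-2,2-dimethyl-2H-chromene-5,8-diyl)bis(1H-indole-1-carboxylate)
Conditions: Pd(OAc)2 (10 mol %), SPhos (20 mol %), K3PO4, 1,4-dioxane/H2O 10:1, 85 °C, Ar
Reagents that add atoms: none
Why: Double Suzuki–Miyaura coupling, in which the electron-rich biarylphosphine SPhos should let zerovalent palladium insert into both di-ortho-substituted C–Br bonds while the N-Boc group tempers protodeboronation of the indol-3-yl boronate and the chromene alkene and free phenol are tolerated under argon.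

Step 5
Reactants: 10 di-tert-butyl 3,3'-(6-hydroxy-7-methoxy-2,2-dimethyl-2H-chromene-5,8-diyl)bis(1H-indole-1-carboxylate)
Product: 11 Kumbicin C, 5,8-di(1H-indol-3-yl)-7-methoxy-2,2-dimethyl-2H-chromen-6-ol
Conditions: K2CO3 (0.5 equiv), MeOH/THF, 45 °C, Ar
Reagents that add atoms: none
Why: Base-catalysed methanolysis of the two indole N-carbamates (acyl transfer from the weakly basic indole nitrogen to methoxide), which should leave the chromene and the hydroquinone monoether untouched under argon; any Boc group already lost in step 4 converges here.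

**Compound list**

1 | 2-hydroxy-4-methoxybenzaldehyde | COc1ccc(C=O)c(O)c1 | starting material
2 | potassium 5-formyl-4-hydroxy-2-methoxyphenyl sulfate | COc1cc(O)c(C=O)cc1OS(=O)(=O)[O-].[K+] | intermediate (not isolated)
3 | 2,5-dihydroxy-4-methoxybenzaldehyde | COc1cc(O)c(C=O)cc1O | intermediate
4 | 3,6-dibromo-2,5-dihydroxy-4-methoxybenzaldehyde | COc1c(Br)c(O)c(C=O)c(Br)c1O | intermediate
5 | (2-methylprop-1-en-1-yl)boronic acid | CC(C)=CB(O)O | starting material
6 | 3,6-dibromo-2-[1-(dibenzylamino)-3-methylbut-2-en-1-yl]-5-methoxybenzene-1,4-diol (racemic) | COc1c(Br)c(O)c(C(C=C(C)C)N(Cc2ccccc2)Cc2ccccc2)c(Br)c1O | intermediate (not isolated)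
7 | (6E)-2,5-dibromo-4-hydroxy-3-methoxy-6-(3-methylbut-2-en-1-ylidene)cyclohexa-2,4-dien-1-one (side-chain C3 on the carbonyl side of the exocyclic alkene) | CC(C)=C/C=C1\C(=O)C(Br)=C(OC)C(O)=C1Br | intermediate (not isolated)
8 | 5,8-dibromo-7-methoxy-2,2-dimethyl-2H-chromen-6-ol | COc1c(O)c(Br)c2c(c1Br)OC(C)(C)C=C2 | intermediate
9 | tert-butyl 3-(4,4,5,5-tetramethyl-1,3,2-dioxaborolan-2-yl)-1H-indole-1-carboxylate | CC(C)(C)OC(=O)n1cc(B2OC(C)(C)C(C)(C)O2)c2ccccc21 | starting material
10 | di-tert-butyl 3,3'-(6-hydroxy-7-methoxy-2,2-dimethyl-2H-chromene-5,8-diyl)bis(1H-indole-1-carboxylate) | COc1c(O)c(-c2cn(C(=O)OC(C)(C)C)c3ccccc23)c2c(c1-c1cn(C(=O)OC(C)(C)C)c3ccccc13)OC(C)(C)C=C2 | intermediate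
11 | Kumbicin C, 5,8-di(1H-indol-3-yl)-7-methoxy-2,2-dimethyl-2H-chromen-6-ol | COc1c(O)c(-c2c[nH]c3ccccc23)c2c(c1-c1c[nH]c3ccccc13)OC(C)(C)C=C2 | target

**Step count and risks**

Total step count: 5. Longest linear sequence: 5 steps (1 → 3 → 4 → 8 → 10 → 11).

Steps most likely to fail:

Step 4 (double Suzuki coupling). What may go wrong: slow oxidative addition at the two hindered C–Br bonds next to a phenoxide, protodeboronation of the indol-3-yl boronate faster than transmetalation, and loss or transfer of Boc under aqueous base. The fallback sets out from 8 and changes both the nucleophile and the protection. The phenol is masked with MOMCl/iPr2NEt to give 5,8-dibromo-7-methoxy-6-(methoxymethoxy)-2,2-dimethyl-2H-chromene F1. Commercial tert-butyl 3-iodo-1H-indole-1-carboxylate is converted with iPrMgCl·LiCl (THF, −20 °C) and then ZnCl2 into [1-(tert-butoxycarbonyl)-1H-indol-3-yl]zinc chloride F2. Base-free Negishi coupling of F1 with F2 (Pd(OAc)2/SPhos, THF, 60 °C) should give di-tert-butyl 3,3'-[7-methoxy-6-(methoxymethoxy)-2,2-dimethyl-2H-chromene-5,8-diyl]bis(1H-indole-1-carboxylate) F3. HCl in MeOH at room temperature should then cleave the acetal, and the route is rejoined at 10.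

Step 2 (dibromination). What may go wrong: oxidation of the hydroquinone to the quinone instead of substitution, ipso attack at the formyl-bearing carbon with loss of the formyl group, and stalling after the first bromination because C6 is activated by one hydroxyl only. The fallback sets out from 3 and installs the C6 bromine as a nucleophile. Oxidation with Ag2O (Et2O, MgSO4) should give the formylquinone 4-methoxy-3,6-dioxocyclohexa-1,4-diene-1-carbaldehyde F4. Conjugate addition of HBr (AcOH/CHCl3, 0 °C) should go to the ring carbon next to the formyl group, the doubly activated position, and give 6-bromo-2,5-dihydroxy-4-methoxybenzaldehyde F5. One equivalent of NBS (MeCN, 0 °C) should then brominate the doubly activated C3, and the route is rejoined at 4.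

Step 3 (key cascade). What may go wrong: protodeboronation of the β,β-disubstituted alkenylboronic acid before transfer, slow alkenyl transfer to an iminium flanked by bromine, incomplete amine elimination, and air oxidation of the hydroquinone. The fallback sets out from 4 and makes the same two bonds in two known operations. Addition of excess (2-methylprop-1-en-1-yl)magnesium bromide, Me2C=CHMgBr (THF, 0 °C; the first two equivalents are spent on the phenols), should give the allylic alcohol 3,6-dibromo-2-(1-hydroxy-3-methylbut-2-en-1-yl)-5-methoxybenzene-1,4-diol F6. Warming with catalytic PPTS in toluene should dehydrate it to the same ortho-quinone methide 7, which closes by oxa-6π electrocyclisation, and the route is rejoined at 8.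

Further compounds
F1 | step 4 | 5,8-dibromo-7-methoxy-6-(methoxymethoxy)-2,2-dimethyl-2H-chromene | COc1c(OCOC)c(Br)c2c(c1Br)OC(C)(C)C=C2
F2 | step 4 | [1-(tert-butoxycarbonyl)-1H-indol-3-yl]zinc chloride | CC(C)(C)OC(=O)n1cc([Zn]Cl)c2ccccc21
F3 | step 4 | di-tert-butyl 3,3'-[7-methoxy-6-(methoxymethoxy)-2,2-dimethyl-2H-chromene-5,8-diyl]bis(1H-indole-1-carboxylate) | COc1c(OCOC)c(-c2cn(C(=O)OC(C)(C)C)c3ccccc23)c2c(c1-c1cn(C(=O)OC(C)(C)C)c3ccccc13)OC(C)(C)C=C2
F4 | step 2 | 4-methoxy-3,6-dioxocyclohexa-1,4-diene-1-carbaldehyde | COC1=CC(=O)C(C=O)=CC1=O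
F5 | step 2 | 6-bromo-2,5-dihydroxy-4-methoxybenzaldehyde | COc1cc(O)c(C=O)c(Br)c1O
F6 | step 3 | 3,6-dibromo-2-(1-hydroxy-3-methylbut-2-en-1-yl)-5-methoxybenzene-1,4-diol (racemic) | COc1c(Br)c(O)c(C(O)C=C(C)C)c(Br)c1O
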